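Over the first 8.00 min of these isothermal runs, compare what each earlier run consumed with what it was given.

| flask | starting material | second substrate | enzyme | impurity | remark |
|---|---|---|---|---|---|
| ochre | 20 mM | 2 equiv | 0.001 mol% | 0.047 µM | run made earlier |
| teal | 20 mM | 2 equiv | 0.0016 mol% | 0.047 µM | run made earlier |
| red | 40 mM | 2 equiv | 0.0021 mol% | 0.047 µM | run made earlier |
| flask | 20 mM | 2.00 equiv | 0.0021 mol% | 0.047 µM |  |

- ochre (time / min: target / %, starting material / %): 1.33: 1.9, 98.7; 3.00: 0.9, 97.9; 4.00: 4.2, 98.0; 6.00: 5.6, 95.4; 8.00: 4.2, 95.1
- teal (time / min: target / %, starting material / %): 1.33: 0.8, 96.5; 3.00: 4.2, 95.9; 4.00: 5.4, 96.4; 6.00: 6.9, 92.3; 8.00: 10.4, 91.2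
- red (time / min: target / %, starting material / %): 0.667: 1.4, 98.7; 2.00: 3.6, 97.6; 3.00: 5.1, 95.1; 5.00: 9.4, 91.4; 8.00: 14.6, 86.9

(standard deviation of a reading: 1 percentage point)

- factor on the rate of making target when 50% of the starting material are converted if second substrate is charged twice over
- factor on the rate when 50% of the starting material are converted if enzyme is charged at 0.02 mol% instead

Does consumption follow the enzyme charged? By the last reading, teal has used 1.80 times ochre's starting material on 1.60 times the enzyme. Red, in absolute amounts and with 40 mM of starting material against ochre's 20 mM, has used 5.35 times on 4.20 times. Both readings, each with a scatter of 1 percentage point, run ahead of the charge.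

So suppose each impurity removes one enzyme, and compute only that correction. Call it the dead share: impurity charged as a fraction of enzyme charged. It is 23.5% for ochre, 14.7% for teal and 5.60% for red. Taking it off turns the charge ratios into 1.78 and 5.18, close to the readings.

What does that promise for the flask? Its dead share is 11.2%, and at 0.02 mol% it would be 1.17%, so my reckoning for the enzyme factor is 10.6. Ochre, teal and red each stand at 2 equiv, so these readings do not test second substrate apart from starting material.

The forecast gives 10.6 (9.5 to 11.5) for the enzyme factor and 1.05 (0.95 to 1.4) for doubling second substrate, holding that "the enzyme looks saturated, near zero order in both".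

The flask gives 0.528 for doubling second substrate and 13.0 for the enzyme.

    starting material + enzyme ⇌ complex A (K = 65.0 L mol⁻¹, k = 3.50 × 10⁵ L mol⁻¹ s⁻¹)
    complex A → enzyme + target (k = 120 s⁻¹)
    second substrate + enzyme ⇌ complex B (K = 230 L mol⁻¹, k = 4.10 × 10⁵ L mol⁻¹ s⁻¹)
    enzyme + impurity → spent catalyst B (k = 1.40 × 10⁶ L mol⁻¹ s⁻¹)
    second substrate + complex A → spent catalyst A (k = 0.0460 L mol⁻¹ s⁻¹)
    complex B → enzyme + second product (k = 100 s⁻¹)

In the flask at 12.0 min, complex B, the resting state at that time, holds 54.1% of the catalyst charged, more than any other form. With impurity at 0% of its charge by then, spent catalyst B stands at 11.2%, against the flask's dead share of 11.2%. For the flask charged at 0.02 mol%, taking off the dead share gives 10.6, and the factor of 13.0 lies above that by 1.23.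

Readings and results were generated by integration with constants of no real substance, and the scatter is random.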